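**Retrosynthetic overview**

1. The last C–C bond made is aryl–C2: the arene carbon para to the 8‑O‑4′ ether oxygen is joined to C2, the benzylic carbon next to ring oxygen O1 of the oxolane. This is done by a Ni‑catalysed stereoconvergent C‑arylation of an anomeric bromide with an arylzinc, followed by one global deprotection.
2. Enabling feature: C2 is the O1‑bound, acetal‑level carbon of the oxolane ring. It can therefore be carried as a lactone carbonyl, then as a lactol acetate (both anomers), then as an O1‑stabilised C2 radical. Its only stereogenic neighbour, C3 (CH2O arm, trans to the C4 aroyl group), steers the aryl group to the 2,3‑trans face.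
3. Oxolane half 23: tandem 1,4‑addition of an aryl‑dithiane anion and α‑alkylation on a (5S)‑menthyloxybutenolide sets C4 and C3; then auxiliary removal to the γ‑lactone, DIBAL, dithiane hydrolysis, and Bn → Ac exchange.
4. Aryl half 11: Mitsunobu inversion on a methyl (R)‑glycerate ether with 4‑bromo‑2,6‑dimethoxyphenol sets C8; Weinreb amide / aryl Grignard; chelation‑controlled reduction sets C7 (erythro); silylation.
5. Ring order: the benzene rings are purchased. The oxolane ring is the butenolide ring of 14, carried through and re‑closed as the γ‑lactone in step 10, before the coupling. No ring is formed in or after step 15.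

Key step: step 15

Remark: butenolide 14 (the antipode of the common l‑menthol‑derived reagent) and (triisopropylsiloxy)methyl chloride are taken as catalogue compounds. The lactol‑level compounds 20–23 and 26 are anomeric mixtures at C2, which is immaterial because C2 is set only in step 15.

**Route**

Step 1
Reactants: 1 methyl (R)-2,3-dihydroxypropanoate
Product: 2 methyl (R)-3-[(tert-butyldimethylsilyl)oxy]-2-hydroxypropanoate
Conditions: TBSCl (1.05 equiv), imidazole, CH2Cl2, −10 → 0 °C
Reagents that add atoms: tert-butyldimethylsilyl chloride, CC(C)(C)[Si](C)(C)Cl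
Why: Selective silylation of the primary hydroxyl of the 1,2-diol (the secondary α-hydroxy ester OH is more hindered and less nucleophilic) should leave the stereocentre untouched and the secondary OH free.

Step 2
Reactants: 2 methyl (R)-3-[(tert-butyldimethylsilyl)oxy]-2-hydroxypropanoate; 3 4-bromo-2,6-dimethoxyphenol
Product: 4 methyl (S)-2-(4-bromo-2,6-dimethoxyphenoxy)-3-[(tert-butyldimethylsilyl)oxy]propanoate
Conditions: PPh3, DIAD, toluene, 0 °C → rt
Reagents that add atoms: none
Why: Mitsunobu etherification of an α-hydroxy ester with an acidic phenol is an SN2 process with inversion, so (R)-C2 should become the (S)-aryl ether that is C8 of the target.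

Step 3
Reactants: 4 methyl (S)-2-(4-bromo-2,6-dimethoxyphenoxy)-3-[(tert-butyldimethylsilyl)oxy]propanoate
Product: 5 (S)-2-(4-bromo-2,6-dimethoxyphenoxy)-3-[(tert-butyldimethylsilyl)oxy]-N-methoxy-N-methylpropanamide
Conditions: MeNH(OMe)·HCl, AlMe3, CH2Cl2, 0 °C → rt; Rochelle salt work-up
Reagents that add atoms: N,O-dimethylhydroxylamine hydrochloride, CNOC.Cl
Why: Weinreb amidation by aminolysis of the ester with the aluminium amide is non-basic, so the α-aryloxy stereocentre should not epimerise, and it provides a mono-addition acyl donor.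

Step 4
Reactants: 6 4-bromo-2-methoxyphenol
Product: 7 (4-bromo-2-methoxyphenoxy)(tert-butyl)dimethylsilane
Conditions: TBSCl, imidazole, DMF, rt
Reagents that add atoms: tert-butyldimethylsilyl chloride, CC(C)(C)[Si](C)(C)Cl
Why: Standard phenol silylation masks the acidic OH for Grignard formation with a group that fluoride removes at the end.

Step 5
Reactants: 7 (4-bromo-2-methoxyphenoxy)(tert-butyl)dimethylsilane; 5 (S)-2-(4-bromo-2,6-dimethoxyphenoxy)-3-[(tert-butyldimethylsilyl)oxy]-N-methoxy-N-methylpropanamide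
Product: 9 (S)-2-(4-bromo-2,6-dimethoxyphenoxy)-3-[(tert-butyldimethylsilyl)oxy]-1-{4-[(tert-butyldimethylsilyl)oxy]-3-methoxyphenyl}propan-1-one, via arylmagnesium bromide 8 (not isolated)
Conditions: 7, Mg turnings, I2 (cat.), THF, 50 °C; solution decanted from Mg; 5, THF, −20 → 0 °C; cold aq. NH4Cl
Reagents that add atoms: none
Why: Grignard addition to a Weinreb amide stops at the chelated tetrahedral intermediate and should give the aryl ketone without over-addition, aryl–aryl Mg/Br exchange with the bromoarene of 5 being negligible at 0 °C and the cold neutral quench preserving the α-stereocentre.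

Step 6
Reactants: 9 (S)-2-(4-bromo-2,6-dimethoxyphenoxy)-3-[(tert-butyldimethylsilyl)oxy]-1-{4-[(tert-butyldimethylsilyl)oxy]-3-methoxyphenyl}propan-1-one
Product: 10 (1R,2S)-2-(4-bromo-2,6-dimethoxyphenoxy)-3-[(tert-butyldimethylsilyl)oxy]-1-{4-[(tert-butyldimethylsilyl)oxy]-3-methoxyphenyl}propan-1-ol (erythro)
Conditions: Zn(BH4)2, Et2O, −30 → 0 °C
Reagents that add atoms: none
Why: Chelation-controlled (Cram-chelate) reduction: zinc bridges the carbonyl and the α-aryloxy oxygen and hydride enters from the side of the small C8–H, which should give the anti (erythro, 7R,8S) carbinol, the silyl ether on O9 blocking the competing β-chelate.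

Step 7
Reactants: 10 (1R,2S)-2-(4-bromo-2,6-dimethoxyphenoxy)-3-[(tert-butyldimethylsilyl)oxy]-1-{4-[(tert-butyldimethylsilyl)oxy]-3-methoxyphenyl}propan-1-ol
Product: 11 5-bromo-2-{[(1R,2S)-1,3-bis[(tert-butyldimethylsilyl)oxy]-1-{4-[(tert-butyldimethylsilyl)oxy]-3-methoxyphenyl}propan-2-yl]oxy}-1,3-dimethoxybenzene
Conditions: TBSOTf, 2,6-lutidine, CH2Cl2, −78 → 0 °C
Reagents that add atoms: tert-butyldimethylsilyl triflate, CC(C)(C)[Si](C)(C)OS(=O)(=O)C(F)(F)F
Why: Silylation of the hindered benzylic alcohol with the triflate/lutidine system should give an all-silyl aryl bromide with no acidic proton, ready for halogen–lithium exchange.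

Step 8
Reactants: 12 4-(benzyloxy)-3,5-dimethoxybenzaldehyde
Product: 13 2-[4-(benzyloxy)-3,5-dimethoxyphenyl]-1,3-dithiane
Conditions: HS(CH2)3SH, BF3·OEt2 (cat.), CH2Cl2, 0 °C → rt
Reagents that add atoms: propane-1,3-dithiol, SCCCS
Why: Lewis-acid-catalysed dithioacetalisation turns the aldehyde into the Corey–Seebach acyl-anion equivalent of the 4-hydroxy-3,5-dimethoxybenzoyl group.

Step 9
Reactants: 13 2-[4-(benzyloxy)-3,5-dimethoxyphenyl]-1,3-dithiane; 14 (5S)-5-{[(1S,2R,5S)-2-isopropyl-5-methylcyclohexyl]oxy}furan-2(5H)-one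
Product: 17 (3R,4S,5S)-4-{2-[4-(benzyloxy)-3,5-dimethoxyphenyl]-1,3-dithian-2-yl}-5-{[(1S,2R,5S)-2-isopropyl-5-methylcyclohexyl]oxy}-3-{[(triisopropylsilyl)oxy]methyl}dihydrofuran-2(3H)-one, via lithiated dithiane 15 (not isolated), via lithium enolate 16 (not isolated)
Conditions: n-BuLi, THF, −78 → −20 °C; 14, −78 °C; (iPr)3SiOCH2Cl, DMPU, −78 → −30 °C
Reagents that add atoms: (triisopropylsiloxy)methyl chloride, CC(C)[Si](OCCl)(C(C)C)C(C)C
Why: Tandem conjugate addition–enolate alkylation on a γ-alkoxybutenolide: the dithiane anion should add 1,4 to C4 anti to the C5 menthyloxy group (sets C4), and the lithium enolate should be alkylated by the α-chloro ether anti to the bulky C4 substituent (sets C3), giving the 3,4-trans-4,5-trans lactone.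

Step 10
Reactants: 17 (3R,4S,5S)-lactone acetal from step 9
Product: 19 (3R,4S)-4-{2-[4-(benzyloxy)-3,5-dimethoxyphenyl]-1,3-dithian-2-yl}-3-{[(triisopropylsilyl)oxy]methyl}dihydrofuran-2(3H)-one, via potassium hydroxy carboxylate 18 (not isolated)
Conditions: NaBH4, KOH, EtOH/H2O, 0 °C → rt; then 2 M HCl to pH 2, rt
Reagents that add atoms: none
Why: Hydroxide opens the lactone acetal to the aldehyde carboxylate with loss of menthol, borohydride reduces the aldehyde in situ and acidification relactonises onto the new primary alcohol, so the carbonyl carbon (future C2) keeps its oxidation level while the auxiliary-bearing carbon becomes C5H2 and C3 (a carboxylate α-carbon) is not epimerised.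

Step 11
Reactants: 19 (3R,4S)-lactone
Product: 20 (3R,4S)-4-{2-[4-(benzyloxy)-3,5-dimethoxyphenyl]-1,3-dithian-2-yl}-3-{[(triisopropylsilyl)oxy]methyl}tetrahydrofuran-2-ol (both anomers)
Conditions: DIBAL-H (1.2 equiv), toluene, −78 °C; Rochelle salt
Reagents that add atoms: none
Why: DIBAL-H half-reduction of a γ-lactone at −78 °C stops at the aluminium hemiacetal and should give the lactol, the dithiane, benzyl ether and TIPS ether being inert.

Step 12
Reactants: 20 (3R,4S)-lactol
Product: 21 (3R,4S)-4-[4-(benzyloxy)-3,5-dimethoxybenzoyl]-3-{[(triisopropylsilyl)oxy]methyl}tetrahydrofuran-2-ol (both anomers)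
Conditions: MeI, CaCO3, MeCN/H2O (4:1), 45 °C
Reagents that add atoms: water, O
Why: S-alkylative hydrolysis of the dithiane (Corey–Seebach unmasking) under carbonate buffering should release the aryl ketone without acid or oxidant, and C4, now α to the ketone, stays in the thermodynamically preferred trans relation to C3.

Step 13
Reactants: 21 (3R,4S)-keto lactol
Product: 22 (3R,4S)-4-(4-hydroxy-3,5-dimethoxybenzoyl)-3-{[(triisopropylsilyl)oxy]methyl}tetrahydrofuran-2-ol (both anomers)
Conditions: H2 (1 atm), 10% Pd/C, EtOAc, rt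
Reagents that add atoms: none
Why: Hydrogenolysis of the aryl benzyl ether is placed here because sulfur is gone and the molecule has as yet no benzylic C–O bond of the 2-aryloxolane or carbinol type, while the electron-rich aryl ketone is reduced only slowly.

Step 14
Reactants: 22 (3R,4S)-phenol lactol
Product: 23 (3R,4S)-4-(4-acetoxy-3,5-dimethoxybenzoyl)-3-{[(triisopropylsilyl)oxy]methyl}tetrahydrofuran-2-yl acetate (both anomers)
Conditions: Ac2O, pyridine, DMAP (cat.), CH2Cl2, 0 °C → rt
Reagents that add atoms: acetic anhydride, CC(=O)OC(C)=O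
Why: One acetylation should convert the lactol into the anomeric acetate (leaving group for the key step) and the phenol into an aryl acetate that is inert to organozinc and nickel.

Step 15
Reactants: 11 tris-TBS aryl bromide; 23 anomeric acetate
Product: 27 4-[(3S,4R,5S)-5-{4-[((1R,2S)-1,3-bis[(tert-butyldimethylsilyl)oxy]-1-{4-[(tert-butyldimethylsilyl)oxy]-3-methoxyphenyl}propan-2-yl)oxy]-3,5-dimethoxyphenyl}-4-{[(triisopropylsilyl)oxy]methyl}tetrahydrofuran-3-carbonyl]-2,6-dimethoxyphenyl acetate, via aryllithium 24 (not isolated), via arylzinc bromide 25 (not isolated), via anomeric bromide 26 (not isolated)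
Conditions: 11: n-BuLi, THF, −78 °C, then ZnBr2, −78 → 0 °C; 23: TMSBr, CH2Cl2, −20 → 0 °C, volatiles removed cold; combined with NiCl2·glyme (10 mol %), 4,4′,4″-tri-tert-butylterpyridine (12 mol %), THF/DMA, −10 °C → rt
Reagents that add atoms: none
Why: TMSBr turns both anomers of acetate 23 into the labile 2-bromooxolane 26, a nickel(I)–aryl species (fed by transmetalation from arylzinc 25) abstracts its bromine to give the O1-stabilised C2 radical that has lost the anomeric configuration, and radical capture at nickel followed by C(sp3)–C(sp2) reductive elimination forms the aryl–C2 bond. The closest known reaction type is the Ni-catalysed Negishi cross-coupling of glycosyl halides with arylzinc reagents used for C-aryl glycosides, a stereoconvergent radical-type coupling. No ring is closed in this step: the oxolane and the three benzene rings are already present and the step only joins the two halves. The one new stereocentre, C2, is set by substrate control, the nickel–aryl unit taking the C2 radical on the face anti to the adjacent C3 CH2OTIPS group (1,2-trans capture, as is typical of furanosyl radicals), which should give the 2,3-trans (2S) product, also the thermodynamically preferred all-trans ring. The step needs facial selectivity at C2 (secured by the bulky silyloxymethyl group on C3, the only neighbour of C2), site selectivity on the arene (fixed by the bromine of 11 para to the ether oxygen, a position a Friedel–Crafts arylation would not reach) and chemoselectivity (arylzinc and low-valent nickel leave the aryl ketone, aryl acetate and silyl ethers alone, and the tridentate ligand suppresses β-hydride elimination to the 2,3-dihydrofuran).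

Step 16
Reactants: 27 protected coupling product
Product: 28 (4-hydroxy-3,5-dimethoxyphenyl)[(3S,4R,5S)-5-(4-{[(1R,2S)-1,3-dihydroxy-1-(4-hydroxy-3-methoxyphenyl)propan-2-yl]oxy}-3,5-dimethoxyphenyl)-4-(hydroxymethyl)tetrahydrofuran-3-yl]methanone (CNP0236429.1)
Conditions: TBAF·3H2O (excess), THF, 0 °C → rt; aq. NH4Cl
Reagents that add atoms: none
Why: Fluoride should cleave the three TBS ethers and the TIPS ether and the basic wet fluoride should also hydrolyse the activated (p-acyl) aryl acetate, the early-formed phenoxide para to the ketone suppressing enolisation so that C4 and the β-alkoxy ketone of the oxolane survive, and no acid touches the two benzylic C–O bonds.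

**Compound list**

1 | methyl (R)-2,3-dihydroxypropanoate (methyl D-glycerate) | COC(=O)[C@H](O)CO | starting material
2 | methyl (R)-3-[(tert-butyldimethylsilyl)oxy]-2-hydroxypropanoate | COC(=O)[C@H](O)CO[Si](C)(C)C(C)(C)C | intermediate
3 | 4-bromo-2,6-dimethoxyphenol | COc1cc(Br)cc(OC)c1O | starting material
4 | methyl (S)-2-(4-bromo-2,6-dimethoxyphenoxy)-3-[(tert-butyldimethylsilyl)oxy]propanoate | COC(=O)[C@@H](Oc1c(OC)cc(Br)cc1OC)CO[Si](C)(C)C(C)(C)C | intermediate
5 | (S)-2-(4-bromo-2,6-dimethoxyphenoxy)-3-[(tert-butyldimethylsilyl)oxy]-N-methoxy-N-methylpropanamide | CON(C)C(=O)[C@@H](Oc1c(OC)cc(Br)cc1OC)CO[Si](C)(C)C(C)(C)C | intermediate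
6 | 4-bromo-2-methoxyphenol | COc1cc(Br)ccc1O | starting material
7 | (4-bromo-2-methoxyphenoxy)(tert-butyl)dimethylsilane | COc1cc(Br)ccc1O[Si](C)(C)C(C)(C)C | intermediate
8 | {4-[(tert-butyldimethylsilyl)oxy]-3-methoxyphenyl}magnesium bromide (formed in situ) | COc1cc([Mg]Br)ccc1O[Si](C)(C)C(C)(C)C | intermediate
9 | (S)-2-(4-bromo-2,6-dimethoxyphenoxy)-3-[(tert-butyldimethylsilyl)oxy]-1-{4-[(tert-butyldimethylsilyl)oxy]-3-methoxyphenyl}propan-1-one | COc1cc(C(=O)[C@@H](Oc2c(OC)cc(Br)cc2OC)CO[Si](C)(C)C(C)(C)C)ccc1O[Si](C)(C)C(C)(C)C | intermediate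
10 | (1R,2S)-2-(4-bromo-2,6-dimethoxyphenoxy)-3-[(tert-butyldimethylsilyl)oxy]-1-{4-[(tert-butyldimethylsilyl)oxy]-3-methoxyphenyl}propan-1-ol (erythro) | COc1cc([C@@H](O)[C@H](CO[Si](C)(C)C(C)(C)C)Oc2c(OC)cc(Br)cc2OC)ccc1O[Si](C)(C)C(C)(C)C | intermediate
11 | 5-bromo-2-{[(1R,2S)-1,3-bis[(tert-butyldimethylsilyl)oxy]-1-{4-[(tert-butyldimethylsilyl)oxy]-3-methoxyphenyl}propan-2-yl]oxy}-1,3-dimethoxybenzene | COc1cc([C@@H](O[Si](C)(C)C(C)(C)C)[C@H](CO[Si](C)(C)C(C)(C)C)Oc2c(OC)cc(Br)cc2OC)ccc1O[Si](C)(C)C(C)(C)C | intermediate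
12 | 4-(benzyloxy)-3,5-dimethoxybenzaldehyde | COc1cc(C=O)cc(OC)c1OCc1ccccc1 | starting material
13 | 2-[4-(benzyloxy)-3,5-dimethoxyphenyl]-1,3-dithiane | COc1cc(C2SCCCS2)cc(OC)c1OCc1ccccc1 | intermediate
14 | (5S)-5-{[(1S,2R,5S)-2-isopropyl-5-methylcyclohexyl]oxy}furan-2(5H)-one [(5S)-5-(d-menthyloxy)butenolide] | C[C@H]1CC[C@@H]([C@H](C1)O[C@H]2OC(=O)C=C2)C(C)C | starting material
15 | 2-lithio-2-[4-(benzyloxy)-3,5-dimethoxyphenyl]-1,3-dithiane (formed in situ) | [Li]C1(c2cc(OC)c(OCc3ccccc3)c(OC)c2)SCCCS1 | intermediate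
16 | lithium enolate of the 1,4-adduct, dithianyl group at C4 trans to the C5 menthyloxy group (formed in situ) | C[C@H]1CC[C@@H]([C@H](C1)O[C@H]2OC(O[Li])=C[C@@H]2C3(c4cc(OC)c(OCc5ccccc5)c(OC)c4)SCCCS3)C(C)C | intermediate
17 | (3R,4S,5S)-4-{2-[4-(benzyloxy)-3,5-dimethoxyphenyl]-1,3-dithian-2-yl}-5-{[(1S,2R,5S)-2-isopropyl-5-methylcyclohexyl]oxy}-3-{[(triisopropylsilyl)oxy]methyl}dihydrofuran-2(3H)-one | C[C@H]1CC[C@@H]([C@H](C1)O[C@H]2OC(=O)[C@@H](CO[Si](C(C)C)(C(C)C)C(C)C)[C@@H]2C3(c4cc(OC)c(OCc5ccccc5)c(OC)c4)SCCCS3)C(C)C | intermediate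
18 | potassium salt of the ring-opened γ-hydroxy acid of 19, both stereocentres as in 19 (formed in situ) | [K+].[O-]C(=O)[C@@H](CO[Si](C(C)C)(C(C)C)C(C)C)[C@@H](CO)C1(c2cc(OC)c(OCc3ccccc3)c(OC)c2)SCCCS1 | intermediate
19 | (3R,4S)-4-{2-[4-(benzyloxy)-3,5-dimethoxyphenyl]-1,3-dithian-2-yl}-3-{[(triisopropylsilyl)oxy]methyl}dihydrofuran-2(3H)-one (3,4-trans) | O=C1OC[C@@H](C2(c3cc(OC)c(OCc4ccccc4)c(OC)c3)SCCCS2)[C@@H]1CO[Si](C(C)C)(C(C)C)C(C)C | intermediate
20 | (3R,4S)-4-{2-[4-(benzyloxy)-3,5-dimethoxyphenyl]-1,3-dithian-2-yl}-3-{[(triisopropylsilyl)oxy]methyl}tetrahydrofuran-2-ol, both anomers | OC1OC[C@@H](C2(c3cc(OC)c(OCc4ccccc4)c(OC)c3)SCCCS2)[C@@H]1CO[Si](C(C)C)(C(C)C)C(C)C | intermediate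
21 | (3R,4S)-4-[4-(benzyloxy)-3,5-dimethoxybenzoyl]-3-{[(triisopropylsilyl)oxy]methyl}tetrahydrofuran-2-ol, both anomers | OC1OC[C@@H](C(=O)c2cc(OC)c(OCc3ccccc3)c(OC)c2)[C@@H]1CO[Si](C(C)C)(C(C)C)C(C)C | intermediate
22 | (3R,4S)-4-(4-hydroxy-3,5-dimethoxybenzoyl)-3-{[(triisopropylsilyl)oxy]methyl}tetrahydrofuran-2-ol, both anomers | OC1OC[C@@H](C(=O)c2cc(OC)c(O)c(OC)c2)[C@@H]1CO[Si](C(C)C)(C(C)C)C(C)C | intermediate
23 | (3R,4S)-4-(4-acetoxy-3,5-dimethoxybenzoyl)-3-{[(triisopropylsilyl)oxy]methyl}tetrahydrofuran-2-yl acetate, both anomers | CC(=O)OC1OC[C@@H](C(=O)c2cc(OC)c(OC(C)=O)c(OC)c2)[C@@H]1CO[Si](C(C)C)(C(C)C)C(C)C | intermediate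
24 | aryllithium from 11, Li in place of Br (formed in situ) | COc1cc([C@@H](O[Si](C)(C)C(C)(C)C)[C@H](CO[Si](C)(C)C(C)(C)C)Oc2c(OC)cc([Li])cc2OC)ccc1O[Si](C)(C)C(C)(C)C | intermediate
25 | arylzinc bromide from 11, ZnBr in place of Br (formed in situ) | COc1cc([C@@H](O[Si](C)(C)C(C)(C)C)[C@H](CO[Si](C)(C)C(C)(C)C)Oc2c(OC)cc([Zn]Br)cc2OC)ccc1O[Si](C)(C)C(C)(C)C | intermediate
26 | 2-bromo analogue of 23 (anomeric bromide, both anomers; C3 and C4 as in 23; formed in situ) | BrC1OC[C@@H](C(=O)c2cc(OC)c(OC(C)=O)c(OC)c2)[C@@H]1CO[Si](C(C)C)(C(C)C)C(C)C | intermediate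
27 | protected target: 4-[(3S,4R,5S)-5-{4-[((1R,2S)-1,3-bis[(tert-butyldimethylsilyl)oxy]-1-{4-[(tert-butyldimethylsilyl)oxy]-3-methoxyphenyl}propan-2-yl)oxy]-3,5-dimethoxyphenyl}-4-{[(triisopropylsilyl)oxy]methyl}tetrahydrofuran-3-carbonyl]-2,6-dimethoxyphenyl acetate | COc1cc([C@@H](O[Si](C)(C)C(C)(C)C)[C@H](CO[Si](C)(C)C(C)(C)C)Oc2c(OC)cc([C@H]3OC[C@@H](C(=O)c4cc(OC)c(OC(C)=O)c(OC)c4)[C@@H]3CO[Si](C(C)C)(C(C)C)C(C)C)cc2OC)ccc1O[Si](C)(C)C(C)(C)C | intermediate
28 | (4-hydroxy-3,5-dimethoxyphenyl)[(3S,4R,5S)-5-(4-{[(1R,2S)-1,3-dihydroxy-1-(4-hydroxy-3-methoxyphenyl)propan-2-yl]oxy}-3,5-dimethoxyphenyl)-4-(hydroxymethyl)tetrahydrofuran-3-yl]methanone | COc1cc([C@@H](O)[C@H](CO)Oc2c(OC)cc([C@H]3OC[C@@H](C(=O)c4cc(OC)c(O)c(OC)c4)[C@@H]3CO)cc2OC)ccc1O | target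

**Step count**

Total: 16 steps. Longest linear sequence: 9 steps (steps 8–16, from 12); the aryl branch is 8 steps (1, 2, 3, 5, 6, 7, 15, 16), with step 4 as a one-step side branch.

**Steps most likely to fail, with fallbacks**

Step 15 (key step). The 2-bromooxolane may lose HBr to the 2,3-dihydrofuran, or undergo β-hydride elimination at nickel, faster than it is arylated, and the radical capture may discriminate the two faces of C2 insufficiently. The fallback sets out from 23 (with arylzinc bromide 25 made from 11 as before) and returns at 27. It replaces the radical coupling of a fleeting halide by a polar substitution on a bench-stable donor. Compound 23 is treated with benzenesulfinic acid and MgBr2·OEt2 in CH2Cl2 at 0 °C to give the anomeric sulfone (3R,4S)-4-(4-acetoxy-3,5-dimethoxybenzoyl)-2-(phenylsulfonyl)-3-{[(triisopropylsilyl)oxy]methyl}tetrahydrofuran F1 (both anomers). F1 and 25 (2 equiv) with ZnBr2 in THF at rt should then undergo sulfone displacement through the O1-stabilised oxocarbenium ion, which again funnels both anomers, with the aryl group delivered anti to the C3 arm, to give 27.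

Step 9. C-alkylation of the hindered lactone enolate by the silyloxymethyl chloride may be slow, or silyl transfer to the enolate oxygen may compete, so that only the protonated 1,4-adduct is obtained. The fallback sets out from 13 and 14 (through enolate 16) and returns at 17. The C–C bond is made by an aldol reaction instead of an alkylation. Enolate 16 is quenched at −78 °C with monomeric formaldehyde (THF solution from cracked paraformaldehyde) to give the 3,4-trans hydroxymethyl lactone acetal (3R,4S,5S)-4-{2-[4-(benzyloxy)-3,5-dimethoxyphenyl]-1,3-dithian-2-yl}-3-(hydroxymethyl)-5-[(1S,2R,5S)-menthyloxy]dihydrofuran-2(3H)-one F2. F2 is then silylated (TIPSCl, imidazole, DMF, rt) to 17.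

Step 6. Chelation by the hindered, weakly basic aryloxy oxygen may be too weak, so that Felkin–Anh delivery of hydride gives mainly the threo (7S,8S) carbinol. The fallback sets out from 9 and returns at 10. Substrate (chelate) control is replaced by catalyst control in a Corey–Bakshi–Shibata reduction: (R)-2-methyl-CBS-oxazaborolidine (20 mol %), BH3·SMe2, THF, −20 °C. With the aryl group as the large substituent, this catalyst should deliver hydride to the face that gives the (1R)-carbinol 10 whatever the chelating ability of the α-substituent. No new compound arises (F0).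

Further compounds
F1 | step 15 | (3R,4S)-4-(4-acetoxy-3,5-dimethoxybenzoyl)-2-(phenylsulfonyl)-3-{[(triisopropylsilyl)oxy]methyl}tetrahydrofuran (both anomers) | O=S(=O)(c1ccccc1)C1OC[C@@H](C(=O)c2cc(OC)c(OC(C)=O)c(OC)c2)[C@@H]1CO[Si](C(C)C)(C(C)C)C(C)C
F2 | step 9 | (3R,4S,5S)-4-{2-[4-(benzyloxy)-3,5-dimethoxyphenyl]-1,3-dithian-2-yl}-3-(hydroxymethyl)-5-{[(1S,2R,5S)-2-isopropyl-5-methylcyclohexyl]oxy}dihydrofuran-2(3H)-one | C[C@H]1CC[C@@H]([C@H](C1)O[C@H]2OC(=O)[C@@H](CO)[C@@H]2C3(c4cc(OC)c(OCc5ccccc5)c(OC)c4)SCCCS3)C(C)C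
F0 | step 6 | none | none
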